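**Retrosynthetic overview**
- The target comes from a catechol aldehyde carrying a ring-B aryl acetate; one borohydride step reduces the CHO and removes the acetate.
- Key step: the catechol C–O bond next to the benzyl group is made by ipso-hydroxylation of a 2-benzyl-6-bromophenol at the benzyl-bearing carbon, followed by a 1,2-benzyl shift. This C–O bond formation fixes the substitution pattern of ring A.
- The diarylmethane C–C bond comes from a Friedel–Crafts benzylation of 3-bromo-4-hydroxybenzaldehyde with the diacetate of 3-bromo-4-hydroxybenzyl alcohol.
- No ring is formed. Both benzene rings are bought intact in 3-bromo-4-hydroxybenzaldehyde; the ring-B electrophile is made first, joined to ring A, and ring A is oxygenated last.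

Assumption: the target SMILES contains no stereocentre, so the compound is achiral and no stereocontrol is needed; the one stereocentre in the route (intermediate 5, racemic) is destroyed in the step that creates it.

**Step 1**
Reactants: 1 3-bromo-4-hydroxybenzaldehyde
Product: 2 2-bromo-4-(hydroxymethyl)phenol (3-bromo-4-hydroxybenzyl alcohol)
Conditions: NaBH4 (1.5 equiv), MeOH, 0 °C → rt; aq. NH4Cl
Reagents that add atoms: none
Why: Borohydride reduction of an aryl aldehyde is chemoselective, leaving the aryl bromide and the phenol untouched, and creates no stereocentre.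

**Step 2**
Reactants: 2 2-bromo-4-(hydroxymethyl)phenol
Product: 3 4-(acetoxymethyl)-2-bromophenyl acetate
Conditions: Ac2O (2.5 equiv), pyridine, DMAP (5 mol %), CH2Cl2, 0 °C → rt
Reagents that add atoms: acetic anhydride, CC(=O)OC(C)=O
Why: DMAP-catalysed O-acetylation turns the benzylic OH into a leaving group and masks the phenol as an electron-poor aryl acetate, which stops quinone-methide self-condensation of the electrophile and later protects ring B from oxidation.

**Step 3**
Reactants: 3 4-(acetoxymethyl)-2-bromophenyl acetate; 1 3-bromo-4-hydroxybenzaldehyde (3 equiv, excess recovered)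
Product: 4 2-bromo-4-(3-bromo-5-formyl-2-hydroxybenzyl)phenyl acetate
Conditions: TfOH (10 mol %), HFIP, 80 °C (sealed tube)
Reagents that add atoms: none
Why: Friedel–Crafts benzylation: the benzylic acetate ionises in TfOH/HFIP and alkylates 1 at C5, its only free position ortho or para to OH, while the acetate-deactivated ring of 3 cannot compete and the product has no second activated site (any O-benzyl ether reverts under the acid).

**Step 4**
Reactants: 4 2-bromo-4-(3-bromo-5-formyl-2-hydroxybenzyl)phenyl acetate
Product: 6 2-bromo-4-(4-bromo-6-formyl-2,3-dihydroxybenzyl)phenyl acetate, via racemic o-quinol 5 (not isolated)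
Conditions: SIBX (1.1 equiv IBX), THF, rt → 40 °C, dilute; filter, aq. NaHCO3 wash; then TfOH (5 mol %), HFIP, 0 °C
Reagents that add atoms: IBX (2-iodoxybenzoic acid, the oxidant in SIBX), O=C1OI(=O)(O)c2ccccc12
Why: Proposed new method: an ipso-hydroxylative dearomatisation with 1,2-benzyl shift (a chemical NIH shift), in which the λ5-iodane binds the phenol oxygen and delivers its oxo ligand to an ortho carbon; because the other ortho carbon carries bromine and is electron-poor, the C–O bond forms at the benzyl-bearing carbon to give o-quinol 5, and protonation of its dienone then drives a semipinacol-type (dienone–phenol) migration of the non-ionisable, acetate-deactivated benzyl group to the neighbouring CH carbon, with aromatisation to catechol 6 and loss of the racemic stereocentre of 5; the closest known reaction types are the SIBX hydroxylative dearomatisation of 2-alkylphenols and the acid-catalysed dienone–phenol rearrangement of 6-benzylcyclohexa-2,4-dienones, which have not been combined or shown on an electron-poor 2-benzyl-6-bromophenol.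

**Step 5**
Reactants: 6 2-bromo-4-(4-bromo-6-formyl-2,3-dihydroxybenzyl)phenyl acetate
Product: 7 6-bromo-3-[(3-bromo-4-hydroxyphenyl)methyl]-4-(hydroxymethyl)benzene-1,2-diol (5-bromo-2-(3-bromo-4-hydroxybenzyl)-3,4-dihydroxybenzyl alcohol, CNP0232913.0)
Conditions: NaBH4 (2 equiv), K2CO3 (0.2 equiv), degassed MeOH, Ar, 0 °C → rt; AcOH quench to pH 5
Reagents that add atoms: none
Why: Borohydride reduction of the aldehyde and base-catalysed methanolysis (transesterification) of the aryl acetate run in the same flask, giving the benzylic alcohol and the free ring-B phenol without touching the aryl bromides or creating a stereocentre.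

**Compound list**
1 | 3-bromo-4-hydroxybenzaldehyde | O=Cc1ccc(O)c(Br)c1 | starting material
2 | 2-bromo-4-(hydroxymethyl)phenol | OCc1ccc(O)c(Br)c1 | intermediate
3 | 4-(acetoxymethyl)-2-bromophenyl acetate | CC(=O)OCc1ccc(OC(C)=O)c(Br)c1 | intermediate
4 | 2-bromo-4-(3-bromo-5-formyl-2-hydroxybenzyl)phenyl acetate | CC(=O)Oc1ccc(Cc2cc(C=O)cc(Br)c2O)cc1Br | intermediate
5 | racemic 2-bromo-4-[(3-bromo-5-formyl-1-hydroxy-2-oxocyclohexa-3,5-dien-1-yl)methyl]phenyl acetate (o-quinol) | O=C1C(Br)=CC(C=O)=CC1(O)Cc1ccc(OC(C)=O)c(Br)c1 | intermediate (not isolated)
6 | 2-bromo-4-(4-bromo-6-formyl-2,3-dihydroxybenzyl)phenyl acetate | CC(=O)Oc1ccc(Cc2c(C=O)cc(Br)c(O)c2O)cc1Br | intermediate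
7 | 6-bromo-3-[(3-bromo-4-hydroxyphenyl)methyl]-4-(hydroxymethyl)benzene-1,2-diol | OCc1cc(Br)c(O)c(O)c1Cc1ccc(O)c(Br)c1 | target

**Totals**
Total step count: 5. Longest linear sequence: 5 (1 → 2 → 3 → 4 → 6 → 7; 1 enters a second time in step 3).

**Steps most likely to fail, with fallbacks**

Step 4, the new step, is the main risk. The phenol of 4 is electron-poor, so oxygen transfer may be slow; oxygen could be delivered to the bromine-bearing carbon instead, with loss of HBr; or o-quinol 5 could dimerise before the acid is added. The fallback uses only known chemistry; it sets out from 1 and from 3 and comes back at 6.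
- Iodination of 1 ortho to the phenol (NIS, cat. TFA, MeCN) gives 3-bromo-4-hydroxy-5-iodobenzaldehyde F1.
- Copper-mediated Ullmann-type hydroxylation of the C–I bond (aq. NaOH, Cu powder/CuSO4, reflux; the iodide reacts ahead of the bromide, as in the classical 5-iodovanillin to 5-hydroxyvanillin conversion) gives 3-bromo-4,5-dihydroxybenzaldehyde F2.
- Friedel–Crafts benzylation of F2 with diacetate 3 under the step-3 conditions then gives 6. Attack is expected ortho to the 5-OH, between OH and CHO, as in halogenation of isovanillin, because the other free position is flanked by Br and CHO. Any regioisomer would be removed by chromatography.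

Step 3 may be sluggish because 1 is a weak nucleophile and the cation from 3 is not stabilised. The fallback reverses the polarity of the coupling; it sets out from 1 and comes back at 4.
- Blanc chloromethylation of 1 (paraformaldehyde, conc. HCl, 60 °C) functionalises the only activated position and gives 3-bromo-5-(chloromethyl)-4-hydroxybenzaldehyde F3.
- This ortho-hydroxybenzyl chloride alkylates 2-bromophenol (Oc1ccccc1Br, used in excess, ZnCl2 cat., 70 °C) at its para position to give 3-bromo-5-(3-bromo-4-hydroxybenzyl)-4-hydroxybenzaldehyde F4.
- Mono-acetylation (Ac2O 1.05 equiv, Et3N, cat. DMAP, CH2Cl2) gives 4. Acetyl transfer equilibrates onto the less acidic, less hindered ring-B phenol, because the acetate of the formyl-substituted phenol is an active ester.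

Step 5 can lose material through air oxidation of the catechol in base or through quinone-methide chemistry of the para-hydroxybenzyl alcohol. The fallback separates the two events and moves the deprotection to the acid side; it sets out from 6 and comes back at 7.
- Acid-catalysed transesterification (AcCl in MeOH to generate HCl, rt; any dimethyl acetal is hydrolysed on aqueous work-up) gives 5-bromo-2-(3-bromo-4-hydroxybenzyl)-3,4-dihydroxybenzaldehyde F5.
- The aldehyde is then reduced under near-neutral Luche conditions (NaBH4, CeCl3·7H2O, EtOH, −20 °C, ascorbic acid/AcOH quench) to 7.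

**Further compounds**
F1 | step 4 | 3-bromo-4-hydroxy-5-iodobenzaldehyde | O=Cc1cc(Br)c(O)c(I)c1
F2 | step 4 | 3-bromo-4,5-dihydroxybenzaldehyde | O=Cc1cc(O)c(O)c(Br)c1
F3 | step 3 | 3-bromo-5-(chloromethyl)-4-hydroxybenzaldehyde | O=Cc1cc(Br)c(O)c(CCl)c1
F4 | step 3 | 3-bromo-5-(3-bromo-4-hydroxybenzyl)-4-hydroxybenzaldehyde | O=Cc1cc(Br)c(O)c(Cc2ccc(O)c(Br)c2)c1
F5 | step 5 | 5-bromo-2-(3-bromo-4-hydroxybenzyl)-3,4-dihydroxybenzaldehyde | O=Cc1cc(Br)c(O)c(O)c1Cc1ccc(O)c(Br)c1
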